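**The invariant.** In this closed flask, solid substrate, starting material, target and twice the self-condensation product add up to the charge at each moment. So your decision for the next run concerns how a fixed count of units splits between two exits.

solid substrate 0.40 M; gas phase 110 mM (held); time 2.5 d

    gas phase ⇌ dissolved gas, rate k1*(csat - [dissolved gas]) (k1 = 5.77 h⁻¹, csat = 110 mM)
    starting material + dissolved gas → target (k2 = 14.0 M⁻¹ h⁻¹)
    2 starting material → self-condensation product (k3 = 2.83 M⁻¹ h⁻¹)
    solid substrate ⇌ starting material, rate k4*(cs4 - [starting material]) while solid is left; crystals form when [starting material] > cs4 (cs4 = 0.39 M, k4 = 0.907 h⁻¹)

- how much target there is at 2.5 d, in percent of the solid substrate charged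
- the change that raises the amount of target at 2.5 d, in percent of the solid substrate charged most ("none" if none brings more than 2 percentage points) (oak / larch / ash / cedar / none)
- amount of target at 2.5 d, in percent of the solid substrate charged, after larch

- percent here means solid substrate units held: one self-condensation product counts as two
- for a step with 2 of a species take k times the square, and two of it per event
- solid substrate is a solid; its amount is given per volume of the solution
- at the start none of the gas is dissolved
- at the start none of the solid substrate is in solution
- run time (flask): 2.5 d

- oak: doubling the dissolution coefficient of step 4, all else as stated
- larch: doubling the solubility in step 4, all else as stated
- ash: doubling the transfer coefficient of step 1, all else as stated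
- cedar: doubling the saturation concentration of gas phase, all else as stated

**Crossing level.** Set the two losses of starting material equal, with dissolved gas at its ceiling 110 mM. The level is then the target constant 14.0 M⁻¹ h⁻¹ times that ceiling, over twice the condensation constant 2.83 M⁻¹ h⁻¹, which gives 0.272 M. I call this the crossing level: the concentration of starting material at which control of its fate changes hands. At any level, with the gas held at that ceiling, the share going to target, the selectivity, is the crossing level over the crossing level plus that level.

**Level reached.** The solid does not enter at once. Dissolving feeds starting material, and with dissolved gas taken at its ceiling I reckon the level at which feed and both losses balance at 0.114 M. That is less than the crossing level, although the charge 0.40 M is more. At that level, and on that same assumption about the gas, my rough share is 70.4 %. On the same assumption, larch raises the balance to 0.198 M, for a rough share of 57.9 %.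

**Next run.** Oak and larch feed harder at the same crossing level, and ash leaves the ceiling where it stands. Cedar moves the crossing level itself to 0.544 M, so I would change that.

**The forecast.** The forecast gives 70 %, 61 % after larch, and cedar, “beating ash”. We differ on larch, 57.9 % against 61 %.

**What ran.** The flask gives 69.8 %, 60.8 % after larch, and cedar, which gains 16 percentage points. The forecast's figure would fail at a charge of 0.228 M or 1.19 M, where the answer has moved 5 points. At 0.0292 d, each step taken net, starting material is made 1.20 times as fast as it is used, and dissolved gas 0.953 times. The flask ends with target 69.8 % beside self-condensation product 30.2 %, on a charge above the crossing level 0.272 M. The neighbour, charged with 0.24 M of solid substrate, below that level, gives 74.3 %.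

(The constants used here were drawn at random within sensible limits; no experiment stands behind them.)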